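## Structural features

The target is the (E)-caffeate of a secondary allylic alcohol on a sesquiterpene core built from two carbocycles joined by a single bond. Ring A is a cyclohex-2-ene: C1 carries the ester oxygen, C2 a methyl group and the C2=C3 double bond, C4 and C6 are methylenes, and C5 is quaternary (methyl, C4, C6, C1'). Ring B is a cyclopentane whose C1' is quaternary (methyl, C5, C2', C5') and whose C2' carries an exocyclic methylene. There are three stereocentres, all S: the adjacent quaternary pair C5/C1', and the carbinol C1, which is 1,3 to C5 across C6 with its oxygen cis to C1' on ring A. Fragile parts are the free catechol (air, base), the allylic ester (ionisation, hydrolysis, acyl transfer), the cinnamate double bond (conjugate addition) and the 1,1-disubstituted alkene next to a quaternary carbon (acid-induced migration into ring B). The real difficulty is the vicinal pair of quaternary stereocentres, which has no heteroatom nearby in the target to steer bond formation, together with placing C1 correctly relative to C5. The key step exploits that C5 and C1' each bear a methyl group and that C2' is at the ketone oxidation level. If the C5 methyl is read as a carbonyl carbon bound through oxygen to C2', the atoms C(=O)–C5–C1'–C2'–O form a γ-lactone fused to ring B, in which C1' is the β-carbon and C5 the α-carbon of a butenolide.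

## Logic of the disconnections

29 ⇒ 28. The two phenolic O–H groups are masked as silyl ethers. A free catechol would not survive carbodiimide acylation, periodinane oxidation or organometallic methylenation. The last forward step must therefore remove silicon without touching the allylic ester, which calls for buffered fluoride.

28 ⇒ 27. The exocyclic C2'=CH2 bond is cut. This alkene is the most acid-sensitive part of the core and should appear late, and cutting it turns C2' into a carbonyl carbon that traces back to a lactone oxygen. The forward methylenation must act on a hindered ketone, must not be basic and must leave the ester alone.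

27 ⇒ 26 ⇒ 22 + 25. The C2' ketone is taken back to the alcohol, then the acyl C–O bond at C1 is cut. This keeps the aromatic acid out of all reductive steps and makes the route convergent. The forward acylation must distinguish two secondary hydroxyls, and it does so on steric grounds: C1–OH is an ordinary allylic alcohol, whereas C2'–OH is flanked by two quaternary carbons in a row.

25 ⇒ 23. The O–Si bonds are cut. The forward step must free the carboxylic acid again while the aryl silyl ethers stay.

22 ⇒ 20 ⇒ 19. The C5 methyl is re-oxidised to a carbonyl and reconnected to the oxygen on C2'. Two unfunctionalised quaternary neighbours thereby become the α- and β-carbons of a cis-fused lactone, a ring that can control both. The forward deoxygenation must take a neopentyl carbon to a methyl without an activated leaving group sitting next to the free C2' hydroxyl (that would close a tetrahydrofuran). This points to the lactol and a Wolff–Kishner reduction.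

19 ⇒ 18. The C1–H bond is cut. C1 becomes a planar carbonyl, and the resulting enone is the retron of an aldol condensation. The forward reduction must be 1,2-selective and face-selective by reagent control, and must spare the lactone.

18 ⇒ 16. The C2=C3 double bond is cut. Ring A opens to two linear arms on C5. In the forward direction only one pairing of enol and carbonyl can close a six-membered ring, so no regiochemical choice arises.

16 ⇒ 15 ⇒ 13. The C1 carbonyl is traced to an alkyne and the C3 aldehyde to a terminal alkene. The arms become hydrocarbon groups that tolerate organometallic reagents, and 13 has the lactone as its only polar group. The forward hydration must put oxygen on C1 and not C2, which participation of the lactone carbonyl secures. The alkene must be cleaved before the alkyne is activated, because 13 is a 1,6-enyne.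

13 ⇒ 8 + 9 + 10. The C1'–CH3 bond and the C5–C6 bond are cut in one operation. Both quaternary centres disappear and three simple components remain, with the single stereocentre of 8 controlling both new ones. The forward step asks for conjugate addition to a tetrasubstituted alkene and for alkylation on the convex face of the bicyclic enolate.

8 ⇒ 7 ⇒ 6 ⇒ 4 + 5. The C5=C1' double bond of 8 is cut (olefination retron), the ketone is taken back to a carbinol, and the ester C–O bond is cut. What remains is a racemic phosphonate acid and a C2-symmetric diol that supplies the only stereochemical information. To avoid racemisation next to the ketone, the ketone is unveiled only after acylation and the ring is closed with a mild amine base.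

4 ⇒ 3 ⇒ 1 + 2. The C4–C5 bond (allyl to phosphonate carbon) and the ethyl ester are cut, leaving two commodity chemicals. The forward alkylation must stop at mono-allylation.

## Other disconnections considered

Alternative 1: The cut runs through the C4–C5 bond of ring A and the C1'–C2' bond of ring B and moves two methyl groups back, so that the whole core unravels to the acyclic (2E,6E)-farnesyl diphosphate A1. In the atom labels used here, the ring A bond made by such a cyclase is C4–C5 (quaternary carbon to the methylene next to the alkene CH), not C5–C6.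

- Forward key step: trichodiene synthase would ionise A1, close both rings, shift a hydride and two methyl groups and end by deprotonation to the exocyclic alkene, giving (−)-trichodiene A2.
- In its favour: one protecting-group-free operation builds both rings and both quaternary carbons. On step economy this is better than the chosen plan.
- Against it here: A2 is (4S,1'S), whereas the target without its C1 oxygen is the (4R,1'S) hydrocarbon A3. A2 is thus the C5 epimer of what is needed, and this enzyme would lead to a diastereomer of the target. A cyclase for A3 would have to be found and expressed. Even from A3, C1 would still need allylic C–H oxidation in a hydrocarbon with two alkenes and four allylic sites, without obvious regio- or stereocontrol.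
- Comparison: on structure the chosen plan is stronger, since 13 has the right C5/C1' relationship and the C1 oxygen arises by construction. On mechanism the alternative relies on an enzyme pocket and the chosen plan on one carbinol centre and a cis ring fusion. On step count the alternative would win clearly if a suitable cyclase existed.

Alternative 2: The C1'–C2' bond is cut and C2' is reattached to the carbon that becomes the C1' methyl, so ring B is expanded back to a cyclohexane epoxide.

- Forward key step: BF3·OEt2 would open the epoxy benzoate A4 (oxirane anti to the benzoyloxy group) at its tertiary carbon, and the benzoyloxy-bearing ring carbon would shift to it with inversion. This contracts the ring and gives the formyl benzoate A5.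
- In its favour: a stereospecific 1,2-shift creates the quaternary C1' together with an aldehyde (later the C1' methyl) and a protected C2' oxygen. This pair does the same job as the lactone of the chosen plan (equal), and the shift is probably more dependable than cuprate addition to a tetrasubstituted butenolide (better on that point).
- Against it here: ring A in A5 is a symmetric 4,4-disubstituted cyclohexanone ketal, so C5 is not yet stereogenic. Its configuration would arise only when the two identical arms of ring A are differentiated under the influence of the remote C1', and nothing in A5 provides that control. The C5–C1' bond also has to be made earlier by other means.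
- Comparison: on structure the chosen plan sets both quaternary centres at once in a defined relation, the alternative only one. On mechanism the cationic shift is the more certain single event. On step economy the preparation of A4 and the later desymmetrisation of ring A make the alternative at best equal and probably longer.

Alternative 3: The C5–C6 and C1'–C5' bonds are cut in a retro-Diels–Alder sense, with C1 and C4' temporarily joined by a double bond.

- Forward key step: buta-1,3-diene A6 would add across the tetrasubstituted alkene of 2,3-dimethylmaleic anhydride A7 to give the meso anhydride A8.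
- In its favour: suprafacial addition fixes the two methyl groups cis. That is exactly the C5/C1' relationship of the target once the anhydride carbons become C4 and C2'. It is more certain than the facial selectivity on which step 6 depends (better on that point), and the materials are cheap and achiral.
- Against it here: A8 is meso, so the absolute configuration requires differentiation of two enantiotopic, neopentyl-type carbonyl groups. The tetrasubstituted dienophile is sluggish. After cleavage of the temporary alkene, four oxidised termini must be told apart, and C2, C3, the C2 methyl and C3' still have to be added and both rings closed.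
- Comparison: on structure A8 holds ten of the fifteen core carbons, whereas 13 holds fourteen, already sorted into the two arms of ring A. On mechanism pericyclic certainty stands against organometallic facial selectivity. On step economy the chosen plan is clearly shorter.

Key step: step 6

Remark on the chemistry: the atom labels C1–C6 (ring A) and C1'–C5' (ring B) of the target are used for the corresponding atoms of every intermediate, and enantiopure (1R,2R)-cyclopentane-1,2-diol is taken as a purchasable building block.

## Route

Step 1
Reactants: 1 triethyl phosphonoacetate; 2 allyl bromide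
Product: 3 ethyl 2-(diethoxyphosphoryl)pent-4-enoate (racemic)
Conditions: NaH, THF, 0 °C; then 2, 0 °C → rt
Reagents that add atoms: allyl bromide (compound 2), C=CCBr
Why: Alkylation of the stabilised phosphonoacetate carbanion (SN2 on an allylic bromide); a slight excess of 1 keeps dialkylation low. The allyl group is the future C4–C3 arm.

Step 2
Reactants: 3 ethyl 2-(diethoxyphosphoryl)pent-4-enoate
Product: 4 2-(diethoxyphosphoryl)pent-4-enoic acid (racemic)
Conditions: NaOH (1.1 equiv), EtOH/H2O, rt; then aq. HCl
Reagents that add atoms: sodium hydroxide, [Na+].[OH-]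
Why: Saponification; hydroxide cleaves the carboxylic ethyl ester much faster than the phosphonate esters, so one equivalent at room temperature frees only the carboxylic acid.

Step 3
Reactants: 4 2-(diethoxyphosphoryl)pent-4-enoic acid; 5 (1R,2R)-cyclopentane-1,2-diol
Product: 6 (1R,2R)-2-hydroxycyclopentyl 2-(diethoxyphosphoryl)pent-4-enoate (both epimers at the phosphonate carbon)
Conditions: DCC, DMAP (cat.), CH2Cl2, 0 °C → rt (5 in threefold excess)
Reagents that add atoms: (1R,2R)-cyclopentane-1,2-diol (compound 5), O[C@@H]1CCC[C@H]1O
Why: Steglich esterification; the two hydroxyls of the C2-symmetric diol are equivalent, so mono-acylation raises no regiochemical question and excess 5 suppresses the diester. The carbinol stereocentres are untouched because the new bond forms at the acyl carbon.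

Step 4
Reactants: 6 (1R,2R)-2-hydroxycyclopentyl 2-(diethoxyphosphoryl)pent-4-enoate
Product: 7 (1R)-2-oxocyclopentyl 2-(diethoxyphosphoryl)pent-4-enoate
Conditions: Dess–Martin periodinane, CH2Cl2, 0 °C → rt
Reagents that add atoms: none
Why: Dess–Martin oxidation of the remaining secondary alcohol under non-basic conditions. The ketone is unveiled only now, as an α-acyloxy ketone, so that no free α-hydroxy ketone (prone to enediol racemisation and dimerisation) is handled; the ester-bearing carbon keeps its R configuration.

Step 5
Reactants: 7 (1R)-2-oxocyclopentyl 2-(diethoxyphosphoryl)pent-4-enoate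
Product: 8 (6aR)-3-(prop-2-en-1-yl)-4,5,6,6a-tetrahydro-2H-cyclopenta[b]furan-2-one
Conditions: LiCl, i-Pr2NEt, MeCN, rt
Reagents that add atoms: none
Why: Intramolecular Horner–Wadsworth–Emmons reaction under Masamune–Roush conditions; the lithium-chelated phosphonate is deprotonated by the amine far more readily than the ketone α-positions and adds to the ketone in a five-membered closure, and loss of diethyl phosphate gives the tetrasubstituted butenolide alkene. The mild base leaves the γ-carbon (future C2') unracemised.

Step 6
Reactants: 8 (6aR)-3-(prop-2-en-1-yl)-4,5,6,6a-tetrahydro-2H-cyclopenta[b]furan-2-one; 9 methylmagnesium bromide; 10 1-bromobut-2-yne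
Product: 13 (3R,3aR,6aR)-3-(but-2-yn-1-yl)-3a-methyl-3-(prop-2-en-1-yl)hexahydro-2H-cyclopenta[b]furan-2-one, via silyl ketene acetal 11 (not isolated), via lithium enolate 12 (not isolated)
Conditions: MeMgBr, CuBr·SMe2 (20 mol%), TMSCl, HMPA, THF, −78 → −40 °C; MeLi, −78 → 0 °C; then 10, −78 °C → rt
Reagents that add atoms: methylmagnesium bromide (compound 9), C[Mg]Br; 1-bromobut-2-yne (compound 10), CC#CCBr
Why: MeMgBr and CuBr·SMe2 form a methylcopper species that π-complexes the butenolide; TMSCl drives the otherwise reluctant oxidative addition at the fully substituted β-carbon C1' to a trivalent copper intermediate, and reductive elimination forms the C1'–CH3 bond and leaves the O-silyl ketene acetal 11. MeLi then cleaves the O–Si bond of 11 to the lithium enolate 12, which displaces bromide from the propargylic bromide 10 in an SN2 reaction at C5 (C5–C6 bond). The closest known reaction type is the copper-catalysed, chlorosilane-accelerated conjugate addition of Grignard reagents to unsaturated lactones with alkylation of the regenerated enolate (three-component coupling). No ring is closed. C1' is controlled by the C2' carbinol centre: the methyl can only enter on the face of the hydrogen at C2', because a bicyclo[3.3.0] lactone must be cis-fused and because the carbocycle shields the other face. C5 is controlled by the resulting cup shape: the electrophile enters the planar enolate on the convex face, syn to the new angular methyl and away from the C5' methylene of the folded carbocycle, so that the allyl group already on C5 ends on the concave side. The step needs 1,4- and not 1,2-addition and no γ-deprotonation (secured by the soft copper reagent and low temperature), and C- and not O-alkylation at a crowded enolate carbon (secured by the lithium counter-ion, HMPA and an unhindered SN2-active bromide).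

Step 7
Reactants: 13 (3R,3aR,6aR)-3-(but-2-yn-1-yl)-3a-methyl-3-(prop-2-en-1-yl)hexahydro-2H-cyclopenta[b]furan-2-one
Product: 15 2-[(3S,3aR,6aR)-3-(but-2-yn-1-yl)-3a-methyl-2-oxohexahydro-2H-cyclopenta[b]furan-3-yl]acetaldehyde, via vicinal diol 14 (not isolated)
Conditions: OsO4 (2 mol%), NaIO4, 2,6-lutidine, dioxane/H2O, rt
Reagents that add atoms: osmium tetroxide, O=[Os](=O)(=O)=O (delivers the oxygen); sodium periodate, [Na+].[O-]I(=O)(=O)=O (terminal oxidant)
Why: Lemieux–Johnson oxidation; OsO4 dihydroxylates only the monosubstituted alkene (the internal alkyne is inert) and periodate cleaves diol 14 to the C3 aldehyde. The alkene is removed before the alkyne is activated because allyl and butynyl on one carbon form a 1,6-enyne that carbophilic catalysts would cycloisomerise.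

Step 8
Reactants: 15 2-[(3S,3aR,6aR)-3-(but-2-yn-1-yl)-3a-methyl-2-oxohexahydro-2H-cyclopenta[b]furan-3-yl]acetaldehyde
Product: 16 2-[(3R,3aR,6aR)-3a-methyl-2-oxo-3-(2-oxobutyl)hexahydro-2H-cyclopenta[b]furan-3-yl]acetaldehyde
Conditions: Ph3PAuNTf2 (3 mol%), THF/H2O, 40 °C
Reagents that add atoms: water, O
Why: Gold-catalysed alkyne hydration with neighbouring-group participation; the lactone carbonyl oxygen attacks the π-activated alkyne in a 5-exo-dig mode at C1 and water opens the resulting cyclic oxocarbenium ion, so the ketone appears at C1 (1,4 to the lactone carbonyl) and not at C2. The aldehyde oxygen can reach the alkyne only at C1 as well (6-exo), so both carbonyls direct to the same carbon.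

Step 9
Reactants: 16 2-[(3R,3aR,6aR)-3a-methyl-2-oxo-3-(2-oxobutyl)hexahydro-2H-cyclopenta[b]furan-3-yl]acetaldehyde
Product: 18 (1R,3a'R,6a'R)-3a',4-dimethylhexahydro-2'H-spiro[cyclohex-4-ene-1,3'-cyclopenta[b]furan]-2',3-dione (ring A as 2-methylcyclohex-2-enone spiro-linked at C5 to the lactone), via aldol adduct 17 (not isolated)
Conditions: p-TsOH·H2O (10 mol%), toluene, 90 °C
Reagents that add atoms: none
Why: Acid-catalysed intramolecular aldol condensation; of all enol/carbonyl pairings only the C2 enol attacking the C3 aldehyde closes a six-membered ring (the others would be four-membered), and dehydration of aldol 17 gives the conjugated C2=C3 enone. C5 is quaternary and cannot epimerise.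

Step 10
Reactants: 18 spiro enone lactone
Product: 19 (1R,3S,3a'R,6a'R)-3-hydroxy-3a',4-dimethylhexahydro-2'H-spiro[cyclohex-4-ene-1,3'-cyclopenta[b]furan]-2'-one (the (1S)-allylic alcohol in target numbering; hydroxyl cis to C1' across ring A)
Conditions: (R)-2-methyl-CBS-oxazaborolidine (20 mol%), catecholborane, toluene, −78 °C
Reagents that add atoms: none
Why: Corey–Bakshi–Shibata reduction under reagent control; with the α-methyl alkenyl side acting as the large group and the C6 methylene as the small one, the (R)-catalyst should deliver hydride to the face that gives the (1S)-alcohol, 1,2-selectively and without touching the lactone. The (1S)-hydroxyl lies trans to the lactone carbonyl across ring A and therefore cannot translactonise.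

Step 11
Reactants: 19 (1S)-hydroxy spirolactone
Product: 20 (1R,3S,3a'R,6a'R)-3a',4-dimethylhexahydro-2'H-spiro[cyclohex-4-ene-1,3'-cyclopenta[b]furan]-2',3-diol (lactol; both anomers)
Conditions: i-Bu2AlH (2.3 equiv), CH2Cl2, −78 °C; aq. KNaC4H4O6 (potassium sodium tartrate)
Reagents that add atoms: none
Why: Partial reduction of a lactone with diisobutylaluminium hydride; the tetrahedral aluminium hemiacetal of this α-quaternary lactone is stable at −78 °C and gives the lactol on work-up, one equivalent being consumed by the free hydroxyl. No stereocentre of the target is affected.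

Step 12
Reactants: 20 lactol
Product: 22 (1S,5S)-5-[(1R,2R)-2-hydroxy-1-methylcyclopentyl]-2,5-dimethylcyclohex-2-en-1-ol, via hydrazone 21 (not isolated)
Conditions: N2H4·H2O, KOH, diethylene glycol, 130 °C then 200 °C
Reagents that add atoms: none
Why: Wolff–Kishner reduction (Huang–Minlon procedure) of a lactol; the ring-opened hydroxy aldehyde is trapped as hydrazone 21, which loses N2 in hot alkali, so the former lactone carbonyl becomes the C5 methyl and the C2' oxygen is released as a free hydroxyl. The aldehyde is non-enolisable and the alkene and alkoxides are inert, so C1, C5, C1' and C2' keep their configuration, and no activated neopentyl leaving group (which would close a tetrahydrofuran onto the C2' oxygen) is ever formed.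

Step 13
Reactants: 23 caffeic acid
Product: 25 (2E)-3-{3,4-bis[(tert-butyldimethylsilyl)oxy]phenyl}prop-2-enoic acid, via silyl ester 24 (not isolated)
Conditions: TBSCl, imidazole, DMF, rt; then AcOH/THF/H2O, rt
Reagents that add atoms: tert-butyldimethylsilyl chloride, CC(C)(C)[Si](C)(C)Cl
Why: Silylation of both phenols and the acid, then selective hydrolysis of the far more labile silyl ester in 24 by aqueous acetic acid. The E alkene is untouched.

Step 14
Reactants: 22 (1S,5S)-5-[(1R,2R)-2-hydroxy-1-methylcyclopentyl]-2,5-dimethylcyclohex-2-en-1-ol; 25 (2E)-3-{3,4-bis[(tert-butyldimethylsilyl)oxy]phenyl}prop-2-enoic acid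
Product: 26 (1S,5S)-5-[(1R,2R)-2-hydroxy-1-methylcyclopentyl]-2,5-dimethylcyclohex-2-en-1-yl (2E)-3-{3,4-bis[(tert-butyldimethylsilyl)oxy]phenyl}prop-2-enoate
Conditions: 25 (1.05 equiv), DCC, DMAP (cat.), CH2Cl2, 0 °C → rt
Reagents that add atoms: acid 25, O=C(O)/C=C/c1ccc(O[Si](C)(C)C(C)(C)C)c(O[Si](C)(C)C(C)(C)C)c1
Why: Steglich esterification (acyl transfer at oxygen, retention at C1). Site selectivity rests on sterics: the C1 hydroxyl is an ordinary allylic secondary alcohol, whereas the C2' hydroxyl is flanked by the quaternary C1' that itself carries the quaternary C5.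

Step 15
Reactants: 26 hydroxy ester
Product: 27 (1S,5S)-2,5-dimethyl-5-[(1R)-1-methyl-2-oxocyclopentyl]cyclohex-2-en-1-yl (2E)-3-{3,4-bis[(tert-butyldimethylsilyl)oxy]phenyl}prop-2-enoate
Conditions: Dess–Martin periodinane, pyridine, CH2Cl2, 0 °C → rt
Reagents that add atoms: none
Why: Dess–Martin oxidation of the hindered C2' alcohol; pyridine buffers the acetic acid so that the allylic ester and the aryl silyl ethers are safe. The α-carbon C1' is quaternary, so nothing can epimerise.

Step 16
Reactants: 27 keto ester
Product: 28 (1S,5S)-2,5-dimethyl-5-[(1S)-1-methyl-2-methylidenecyclopentyl]cyclohex-2-en-1-yl (2E)-3-{3,4-bis[(tert-butyldimethylsilyl)oxy]phenyl}prop-2-enoate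
Conditions: Zn, CH2Br2, TiCl4, THF, −40 → 5 °C (reagent); then 27, CH2Cl2, rt
Reagents that add atoms: dibromomethane, BrCBr
Why: Takai–Lombardo methylenation; the geminal dizinc species from Zn and CH2Br2, activated by TiCl4, adds to the ketone and eliminates a metal oxide. The reagent is non-basic, suited to hindered enolisable ketones and does not attack esters; no stereocentre is formed.

Step 17
Reactants: 28 bis-silyl ether of the target
Product: 29 (1S,5S)-2,5-dimethyl-5-[(1S)-1-methyl-2-methylidenecyclopentyl]cyclohex-2-en-1-yl (2E)-3-(3,4-dihydroxyphenyl)prop-2-enoate (CNP0268865.1)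
Conditions: TBAF, AcOH, THF, 0 °C
Reagents that add atoms: none
Why: Fluoride cleavage of the two aryl silyl ethers, buffered with acetic acid so that the phenoxides are protonated at once and the allylic ester is neither hydrolysed nor transesterified. The alkenes and all three stereocentres are untouched.

## Compound list

1 | triethyl phosphonoacetate | CCOC(=O)CP(=O)(OCC)OCC | starting material
2 | allyl bromide | C=CCBr | starting material
3 | ethyl 2-(diethoxyphosphoryl)pent-4-enoate (racemic) | CCOC(=O)C(CC=C)P(=O)(OCC)OCC | intermediate
4 | 2-(diethoxyphosphoryl)pent-4-enoic acid (racemic) | OC(=O)C(CC=C)P(=O)(OCC)OCC | intermediate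
5 | (1R,2R)-cyclopentane-1,2-diol | O[C@@H]1CCC[C@H]1O | starting material
6 | (1R,2R)-2-hydroxycyclopentyl 2-(diethoxyphosphoryl)pent-4-enoate (epimers at the phosphonate carbon) | C=CCC(C(=O)O[C@@H]1CCC[C@H]1O)P(=O)(OCC)OCC | intermediate
7 | (1R)-2-oxocyclopentyl 2-(diethoxyphosphoryl)pent-4-enoate | C=CCC(C(=O)O[C@@H]1CCCC1=O)P(=O)(OCC)OCC | intermediate
8 | (6aR)-3-(prop-2-en-1-yl)-4,5,6,6a-tetrahydro-2H-cyclopenta[b]furan-2-one | O=C1O[C@@H]2CCCC2=C1CC=C | intermediate
9 | methylmagnesium bromide | C[Mg]Br | starting material
10 | 1-bromobut-2-yne | CC#CCBr | starting material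
11 | trimethyl{[(3aR,6aR)-3a-methyl-3-(prop-2-en-1-yl)-4,5,6,6a-tetrahydro-3aH-cyclopenta[b]furan-2-yl]oxy}silane (not isolated) | C=CCC1=C(O[Si](C)(C)C)O[C@@H]2CCC[C@]12C | intermediate
12 | lithium (3aR,6aR)-3a-methyl-3-(prop-2-en-1-yl)-4,5,6,6a-tetrahydro-3aH-cyclopenta[b]furan-2-olate (not isolated) | C=CCC1=C(O[Li])O[C@@H]2CCC[C@]12C | intermediate
13 | (3R,3aR,6aR)-3-(but-2-yn-1-yl)-3a-methyl-3-(prop-2-en-1-yl)hexahydro-2H-cyclopenta[b]furan-2-one | O=C1O[C@@H]2CCC[C@]2(C)[C@@]1(CC=C)CC#CC | intermediate
14 | (3S,3aR,6aR)-3-(but-2-yn-1-yl)-3-(2,3-dihydroxypropyl)-3a-methylhexahydro-2H-cyclopenta[b]furan-2-one (both carbinol epimers; not isolated) | O=C1O[C@@H]2CCC[C@]2(C)[C@@]1(CC(O)CO)CC#CC | intermediate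
15 | 2-[(3S,3aR,6aR)-3-(but-2-yn-1-yl)-3a-methyl-2-oxohexahydro-2H-cyclopenta[b]furan-3-yl]acetaldehyde | O=C1O[C@@H]2CCC[C@]2(C)[C@@]1(CC=O)CC#CC | intermediate
16 | 2-[(3R,3aR,6aR)-3a-methyl-2-oxo-3-(2-oxobutyl)hexahydro-2H-cyclopenta[b]furan-3-yl]acetaldehyde | O=C1O[C@@H]2CCC[C@]2(C)[C@@]1(CC=O)CC(=O)CC | intermediate
17 | (1R,3a'R,6a'R)-5-hydroxy-3a',4-dimethylhexahydro-2'H-spiro[cyclohexane-1,3'-cyclopenta[b]furan]-2',3-dione (epimers at the two new ring A centres; not isolated) | O=C1O[C@@H]2CCC[C@]2(C)[C@]13CC(O)C(C)C(=O)C3 | intermediate
18 | (1R,3a'R,6a'R)-3a',4-dimethylhexahydro-2'H-spiro[cyclohex-4-ene-1,3'-cyclopenta[b]furan]-2',3-dione | O=C1O[C@@H]2CCC[C@]2(C)[C@]13CC=C(C)C(=O)C3 | intermediate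
19 | (1R,3S,3a'R,6a'R)-3-hydroxy-3a',4-dimethylhexahydro-2'H-spiro[cyclohex-4-ene-1,3'-cyclopenta[b]furan]-2'-one | O=C1O[C@@H]2CCC[C@]2(C)[C@]13CC=C(C)[C@@H](O)C3 | intermediate
20 | (1R,3S,3a'R,6a'R)-3a',4-dimethylhexahydro-2'H-spiro[cyclohex-4-ene-1,3'-cyclopenta[b]furan]-2',3-diol (lactol, both anomers) | OC1O[C@@H]2CCC[C@]2(C)[C@]13CC=C(C)[C@@H](O)C3 | intermediate
21 | (1S,5R)-5-[(E)-hydrazinylidenemethyl]-5-[(1R,2R)-2-hydroxy-1-methylcyclopentyl]-2-methylcyclohex-2-en-1-ol (not isolated) | O[C@@H]1CCC[C@]1(C)[C@@]1(/C=N/N)CC=C(C)[C@@H](O)C1 | intermediate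
22 | (1S,5S)-5-[(1R,2R)-2-hydroxy-1-methylcyclopentyl]-2,5-dimethylcyclohex-2-en-1-ol | O[C@@H]1CCC[C@]1(C)[C@@]1(C)CC=C(C)[C@@H](O)C1 | intermediate
23 | caffeic acid, (2E)-3-(3,4-dihydroxyphenyl)prop-2-enoic acid | O=C(O)/C=C/c1ccc(O)c(O)c1 | starting material
24 | tert-butyldimethylsilyl (2E)-3-{3,4-bis[(tert-butyldimethylsilyl)oxy]phenyl}prop-2-enoate (not isolated) | CC(C)(C)[Si](C)(C)OC(=O)/C=C/c1ccc(O[Si](C)(C)C(C)(C)C)c(O[Si](C)(C)C(C)(C)C)c1 | intermediate
25 | (2E)-3-{3,4-bis[(tert-butyldimethylsilyl)oxy]phenyl}prop-2-enoic acid | O=C(O)/C=C/c1ccc(O[Si](C)(C)C(C)(C)C)c(O[Si](C)(C)C(C)(C)C)c1 | intermediate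
26 | (1S,5S)-5-[(1R,2R)-2-hydroxy-1-methylcyclopentyl]-2,5-dimethylcyclohex-2-en-1-yl (2E)-3-{3,4-bis[(tert-butyldimethylsilyl)oxy]phenyl}prop-2-enoate | O[C@@H]1CCC[C@]1(C)[C@@]1(C)CC=C(C)[C@@H](OC(=O)/C=C/c2ccc(O[Si](C)(C)C(C)(C)C)c(O[Si](C)(C)C(C)(C)C)c2)C1 | intermediate
27 | (1S,5S)-2,5-dimethyl-5-[(1R)-1-methyl-2-oxocyclopentyl]cyclohex-2-en-1-yl (2E)-3-{3,4-bis[(tert-butyldimethylsilyl)oxy]phenyl}prop-2-enoate | O=C1CCC[C@]1(C)[C@@]1(C)CC=C(C)[C@@H](OC(=O)/C=C/c2ccc(O[Si](C)(C)C(C)(C)C)c(O[Si](C)(C)C(C)(C)C)c2)C1 | intermediate
28 | (1S,5S)-2,5-dimethyl-5-[(1S)-1-methyl-2-methylidenecyclopentyl]cyclohex-2-en-1-yl (2E)-3-{3,4-bis[(tert-butyldimethylsilyl)oxy]phenyl}prop-2-enoate | C=C1CCC[C@]1(C)[C@@]1(C)CC=C(C)[C@@H](OC(=O)/C=C/c2ccc(O[Si](C)(C)C(C)(C)C)c(O[Si](C)(C)C(C)(C)C)c2)C1 | intermediate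
29 | (1S,5S)-2,5-dimethyl-5-[(1S)-1-methyl-2-methylidenecyclopentyl]cyclohex-2-en-1-yl (2E)-3-(3,4-dihydroxyphenyl)prop-2-enoate | C=C1CCC[C@]1(C)[C@@]1(C)CC=C(C)[C@@H](OC(=O)/C=C/c2ccc(O)c(O)c2)C1 | target

## Step count and least certain steps

Total step count: 17 steps. Longest linear sequence: 16 steps (from 1 to 29 through steps 1–12 and 14–17); step 13 is the one-step side branch.

**Step 6 (key step).** The conjugate addition may stall at the tetrasubstituted, α-allylated β-carbon; a slow addition lets γ-deprotonation to the aromatic 2-silyloxyfuran compete, which would erase the C2' stereocentre. A second risk is insufficient preference of the bromide for the convex face, because the angular methyl sits on that face. The fallback separates the three bond formations so that the cuprate meets a less substituted alkene. It sets out from 5, which is esterified with diethylphosphonoacetic acid (DCC, DMAP) to (1R,2R)-2-hydroxycyclopentyl 2-(diethoxyphosphoryl)acetate F1. Dess–Martin oxidation gives (1R)-2-oxocyclopentyl 2-(diethoxyphosphoryl)acetate F2, and ring closure (LiCl, i-Pr2NEt) gives (6aR)-4,5,6,6a-tetrahydro-2H-cyclopenta[b]furan-2-one F3. Me2CuLi/TMSCl then adds to the now trisubstituted alkene to give (3aR,6aR)-3a-methylhexahydro-2H-cyclopenta[b]furan-2-one F4. Allylation (LDA, 2) gives (3aR,6aR)-3a-methyl-3-(prop-2-en-1-yl)hexahydro-2H-cyclopenta[b]furan-2-one F5, and alkylation of its enolate (LDA, HMPA, 10) comes back to the route at 13. Should the enolate prefer the concave face, the order in which 2 and 10 are introduced would be reversed.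

**Step 12.** Hydrazone formation from the neopentyl lactol may be incomplete, and the hot alkali may damage the allylic alkoxide (double-bond migration). The fallback reaches the methyl group under mild, nearly neutral conditions. It sets out from 20, which is condensed with p-toluenesulfonylhydrazide (MeOH, 50 °C) to the tosylhydrazone (1S,5R)-5-[(1R,2R)-2-hydroxy-1-methylcyclopentyl]-2-methyl-5-{(E)-[2-(4-methylbenzenesulfonyl)hydrazinylidene]methyl}cyclohex-2-en-1-ol F6. Reduction with catecholborane and then NaOAc·3H2O at 60 °C (hydride addition to C=N, loss of sulfinate, fragmentation of the diazene) comes back to the route at 22.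

**Step 14.** Site selectivity between the two secondary hydroxyls may be insufficient (acylation at C2' or double acylation), or the reaction may be slow. The fallback forms the C1–O bond with inversion instead of retention, because a Mitsunobu displacement cannot take place at the neopentyl-type C2' carbinol; it would also serve if the reduction in step 10 gave the wrong face. It sets out from 18, which is reduced with the (S)-configured oxazaborolidine and catecholborane to (1R,3R,3a'R,6a'R)-3-hydroxy-3a',4-dimethylhexahydro-2'H-spiro[cyclohex-4-ene-1,3'-cyclopenta[b]furan]-2'-one F7. i-Bu2AlH gives the lactol (1R,3R,3a'R,6a'R)-3a',4-dimethylhexahydro-2'H-spiro[cyclohex-4-ene-1,3'-cyclopenta[b]furan]-2',3-diol F8. Huang–Minlon reduction then passes through (1R,5R)-5-[(E)-hydrazinylidenemethyl]-5-[(1R,2R)-2-hydroxy-1-methylcyclopentyl]-2-methylcyclohex-2-en-1-ol F9 to (1R,5S)-5-[(1R,2R)-2-hydroxy-1-methylcyclopentyl]-2,5-dimethylcyclohex-2-en-1-ol F10. Coupling of F10 with 25 (PPh3, diisopropyl azodicarboxylate, THF, 0 °C) comes back to the route at 26.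

**Step 16.** The very hindered C2' ketone may not react with the dizinc reagent, or the titanium Lewis acid may ionise the allylic ester. The fallback olefinates before the ester is present, with a Wittig reagent that tolerates forcing conditions. It sets out from 22, which is silylated at the less hindered C1 hydroxyl (TBSCl, imidazole) to (1R,2R)-2-[(1S,5S)-5-{[tert-butyl(dimethyl)silyl]oxy}-1,4-dimethylcyclohex-3-en-1-yl]-2-methylcyclopentan-1-ol F11. Dess–Martin oxidation gives (2R)-2-[(1S,5S)-5-{[tert-butyl(dimethyl)silyl]oxy}-1,4-dimethylcyclohex-3-en-1-yl]-2-methylcyclopentan-1-one F12. Ph3P=CH2 (from Ph3PCH3Br and KOt-Bu, toluene, 90 °C) gives tert-butyl(dimethyl){[(1S,5S)-2,5-dimethyl-5-[(1S)-1-methyl-2-methylidenecyclopentyl]cyclohex-2-en-1-yl]oxy}silane F13. TBAF gives (1S,5S)-2,5-dimethyl-5-[(1S)-1-methyl-2-methylidenecyclopentyl]cyclohex-2-en-1-ol F14, and Steglich esterification of F14 with 25 comes back to the route at 28.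

## Further compounds

F1 | step 6 | (1R,2R)-2-hydroxycyclopentyl 2-(diethoxyphosphoryl)acetate | CCOP(=O)(CC(=O)O[C@@H]1CCC[C@H]1O)OCC
F2 | step 6 | (1R)-2-oxocyclopentyl 2-(diethoxyphosphoryl)acetate | CCOP(=O)(CC(=O)O[C@@H]1CCCC1=O)OCC
F3 | step 6 | (6aR)-4,5,6,6a-tetrahydro-2H-cyclopenta[b]furan-2-one | O=C1C=C2CCC[C@H]2O1
F4 | step 6 | (3aR,6aR)-3a-methylhexahydro-2H-cyclopenta[b]furan-2-one | O=C1C[C@@]2(C)CCC[C@H]2O1
F5 | step 6 | (3aR,6aR)-3a-methyl-3-(prop-2-en-1-yl)hexahydro-2H-cyclopenta[b]furan-2-one (both C3 epimers) | O=C1O[C@@H]2CCC[C@]2(C)C1CC=C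
F6 | step 12 | (1S,5R)-5-[(1R,2R)-2-hydroxy-1-methylcyclopentyl]-2-methyl-5-{(E)-[2-(4-methylbenzenesulfonyl)hydrazinylidene]methyl}cyclohex-2-en-1-ol | O[C@@H]1CCC[C@]1(C)[C@@]1(/C=N/NS(=O)(=O)c2ccc(C)cc2)CC=C(C)[C@@H](O)C1
F7 | step 14 | (1R,3R,3a'R,6a'R)-3-hydroxy-3a',4-dimethylhexahydro-2'H-spiro[cyclohex-4-ene-1,3'-cyclopenta[b]furan]-2'-one | O=C1O[C@@H]2CCC[C@]2(C)[C@]13CC=C(C)[C@H](O)C3
F8 | step 14 | (1R,3R,3a'R,6a'R)-3a',4-dimethylhexahydro-2'H-spiro[cyclohex-4-ene-1,3'-cyclopenta[b]furan]-2',3-diol (both anomers) | OC1O[C@@H]2CCC[C@]2(C)[C@]13CC=C(C)[C@H](O)C3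
F9 | step 14 | (1R,5R)-5-[(E)-hydrazinylidenemethyl]-5-[(1R,2R)-2-hydroxy-1-methylcyclopentyl]-2-methylcyclohex-2-en-1-ol | O[C@@H]1CCC[C@]1(C)[C@@]1(/C=N/N)CC=C(C)[C@H](O)C1
F10 | step 14 | (1R,5S)-5-[(1R,2R)-2-hydroxy-1-methylcyclopentyl]-2,5-dimethylcyclohex-2-en-1-ol | O[C@@H]1CCC[C@]1(C)[C@@]1(C)CC=C(C)[C@H](O)C1
F11 | step 16 | (1R,2R)-2-[(1S,5S)-5-{[tert-butyl(dimethyl)silyl]oxy}-1,4-dimethylcyclohex-3-en-1-yl]-2-methylcyclopentan-1-ol | O[C@@H]1CCC[C@]1(C)[C@@]1(C)CC=C(C)[C@@H](O[Si](C)(C)C(C)(C)C)C1
F12 | step 16 | (2R)-2-[(1S,5S)-5-{[tert-butyl(dimethyl)silyl]oxy}-1,4-dimethylcyclohex-3-en-1-yl]-2-methylcyclopentan-1-one | O=C1CCC[C@]1(C)[C@@]1(C)CC=C(C)[C@@H](O[Si](C)(C)C(C)(C)C)C1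
F13 | step 16 | tert-butyl(dimethyl){[(1S,5S)-2,5-dimethyl-5-[(1S)-1-methyl-2-methylidenecyclopentyl]cyclohex-2-en-1-yl]oxy}silane | C=C1CCC[C@]1(C)[C@@]1(C)CC=C(C)[C@@H](O[Si](C)(C)C(C)(C)C)C1
F14 | step 16 | (1S,5S)-2,5-dimethyl-5-[(1S)-1-methyl-2-methylidenecyclopentyl]cyclohex-2-en-1-ol | C=C1CCC[C@]1(C)[C@@]1(C)CC=C(C)[C@@H](O)C1
A1 | alternative 1 | (2E,6E)-farnesyl diphosphate | CC(C)=CCC/C(C)=C/CC/C(C)=C/COP(=O)(O)OP(=O)(O)O
A2 | alternative 1 | (−)-trichodiene, (4S)-1,4-dimethyl-4-[(1S)-1-methyl-2-methylidenecyclopentyl]cyclohexene | C=C1CCC[C@]1(C)[C@@]1(C)CCC(C)=CC1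
A3 | alternative 1 | (4R)-1,4-dimethyl-4-[(1S)-1-methyl-2-methylidenecyclopentyl]cyclohexene (C5 epimer of A2; deoxy core of the target) | C=C1CCC[C@]1(C)[C@]1(C)CCC(C)=CC1
A4 | alternative 2 | 6-(8-methyl-1,4-dioxaspiro[4.5]decan-8-yl)-7-oxabicyclo[4.1.0]heptan-2-yl benzoate (oxirane anti to the benzoyloxy group) | O=C(O[C@@H]1CCC[C@@]2(C3(C)CCC4(CC3)OCCO4)O[C@@H]12)c1ccccc1
A5 | alternative 2 | 2-formyl-2-(8-methyl-1,4-dioxaspiro[4.5]decan-8-yl)cyclopentyl benzoate | O=C[C@]1(C2(C)CCC3(CC2)OCCO3)CCC[C@H]1OC(=O)c1ccccc1
A6 | alternative 3 | buta-1,3-diene | C=CC=C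
A7 | alternative 3 | 2,3-dimethylmaleic anhydride | CC1=C(C)C(=O)OC1=O
A8 | alternative 3 | cis-1,2-dimethylcyclohex-4-ene-1,2-dicarboxylic anhydride (meso) | C[C@@]12CC=CC[C@]1(C)C(=O)OC2=O
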